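**Plan**

Germacrane numbering: ring A = ten-membered carbocycle C1–C10 (C1 ketone, Z C4=C5); ring B = 3(2H)-furanone (O, C10, C1, C2, C3); ring C = lactone (O, C6, C7, C11, C12); C13 = exocyclic CH2, C14 = methyl on C10, C15 = CH2OH on C4.
Cuts, in order: the C8 O–acyl bond, C11=C13, the lactone O–C12 bond (ring C), C5–C6 (ring A), C7–C8, then C2–C3 and O–C3 (ring B), and C4–C15 with C5–I.
Forward: ring B is made first from a citramalate-derived ketol and a (Z)-iodoacrylic acid; the chain is extended at C8 by an anti-aldol; ring A closes at C5–C6; ring C closes last, followed by methylenation and esterification.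
Stereochemistry: C10 from (S)-citramalic acid; C7 and C8 from an oxazolidinone-controlled anti-aldol; C6 from the ring closure under control of C7; the Z C4=C5 olefin from the iodo-aldol of methyl propiolate.
Enabling feature: C6 is a secondary allylic carbinol carbon bonded to sp2 C5 of the Z C4=C5 olefin of ring A and flanked by the stereocentre C7, the pattern left by a C5 alkenylmetal adding to a C6 aldehyde.

Key step: step 17

Remark on the chemistry: C12 is carried as a tert-butyl ester, so that the C6 primary alcohol formed when the auxiliary is removed cannot lactonize before the C6 aldehyde is made; C15 carries TBDPS and C8 carries TBS so that each silyl ether can be removed in turn.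

**Route**

Step 1
Reactants: 1 methyl propiolate
Product: 2 methyl (Z)-2-(hydroxymethyl)-3-iodoacrylate
Conditions: MgI2, monomeric CH2O (from cracked paraformaldehyde), CH2Cl2, −20 to 0 °C
Reagents that add atoms: formaldehyde C=O; magnesium diiodide [Mg+2].[I-].[I-]
Why: Iodide adds to the propiolate to give a magnesium β-iodoallenolate that is trapped at carbon by formaldehyde (β-iodo Morita–Baylis–Hillman, or iodo-aldol, reaction); the aldehyde enters in the plane of the CHI terminus on the side of hydrogen, so iodine ends cis to the ester, the Z geometry that later places C5 cis to C3.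

Step 2
Reactants: 2 methyl (Z)-2-(hydroxymethyl)-3-iodoacrylate
Product: 3 methyl (Z)-2-[(tert-butyldiphenylsilyloxy)methyl]-3-iodoacrylate
Conditions: TBDPSCl, imidazole, CH2Cl2, 0 °C to rt
Reagents that add atoms: tert-butyl(chloro)diphenylsilane CC(C)(C)[Si](Cl)(c1ccccc1)c1ccccc1
Why: Standard silylation of a primary alcohol with a silyl chloride and imidazole; the TBDPS ether is chosen because it should outlast the Lewis acids, the acid steps and both later TBS cleavages.

Step 3
Reactants: 3 methyl (Z)-2-[(tert-butyldiphenylsilyloxy)methyl]-3-iodoacrylate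
Product: 4 (Z)-2-[(tert-butyldiphenylsilyloxy)methyl]-3-iodoacrylic acid
Conditions: LiOH, THF/H2O, 0 °C; then 1 M HCl to pH 3
Reagents that add atoms: lithium hydroxide [Li+].[OH-]
Why: Saponification of the methyl ester at 0 °C should be faster than addition–elimination of hydroxide at the hindered β-iodo carbon, so the acid is expected with the Z iodoalkene and the silyl ether intact.

Step 4
Reactants: 5 (S)-citramalic acid
Product: 6 2-[(S)-2,2,4-trimethyl-5-oxo-1,3-dioxolan-4-yl]acetic acid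
Conditions: 2,2-dimethoxypropane, pyridinium p-toluenesulfonate (cat.), rt
Reagents that add atoms: 2,2-dimethoxypropane COC(C)(C)OC
Why: Acetonide formation (transketalization) ties the tertiary hydroxyl and the adjacent carboxyl into a five-membered dioxolanone and leaves the distal C8 carboxyl free, as is known for malic and citramalic acid; the C10 stereocentre is not touched.

Step 5
Reactants: 6 2-[(S)-2,2,4-trimethyl-5-oxo-1,3-dioxolan-4-yl]acetic acid
Product: 7 (S)-5-(2-hydroxyethyl)-2,2,5-trimethyl-1,3-dioxolan-4-one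
Conditions: BH3·SMe2, THF, 0 °C to rt; MeOH quench
Reagents that add atoms: none
Why: Borane reduces a free carboxylic acid far faster than an ester-type carbonyl (chemoselective acid reduction), so only C8 is reduced.

Step 6
Reactants: 7 (S)-5-(2-hydroxyethyl)-2,2,5-trimethyl-1,3-dioxolan-4-one
Product: 8 (S)-2,4-dihydroxy-N-methoxy-N,2-dimethylbutanamide
Conditions: MeNH(OMe)·HCl, AlMe3, CH2Cl2, 0 °C to rt; aq. potassium sodium tartrate; used crude
Reagents that add atoms: N,O-dimethylhydroxylamine hydrochloride CNOC.Cl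
Why: Aminolysis of the activated dioxolanone carbonyl by the aluminium amide (Weinreb amide formation) releases acetone and the tertiary hydroxyl; any hydroxy lactone formed from 7 by translactonization is opened to the same amide, which is taken on crude to avoid relactonization.

Step 7
Reactants: 8 (S)-2,4-dihydroxy-N-methoxy-N,2-dimethylbutanamide
Product: 10 (S)-4-(tert-butyldimethylsilyloxy)-N-methoxy-N,2-dimethyl-2-(trimethylsilyloxy)butanamide, via mono-TBS ether 9 (not isolated)
Conditions: TBSCl, imidazole, DMF, 0 °C; then TMSCl, rt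
Reagents that add atoms: tert-butyl(chloro)dimethylsilane CC(C)(C)[Si](C)(C)Cl; chlorotrimethylsilane C[Si](C)(C)Cl
Why: Silylation with silyl chlorides and imidazole: the bulky TBSCl takes only the primary hydroxyl and the small TMSCl then caps the tertiary one, which blocks relactonization and later O-acylation.

Step 8
Reactants: 10 (S)-4-(tert-butyldimethylsilyloxy)-N-methoxy-N,2-dimethyl-2-(trimethylsilyloxy)butanamide
Product: 11 (S)-5-(tert-butyldimethylsilyloxy)-3-methyl-3-(trimethylsilyloxy)pentan-2-one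
Conditions: MeMgBr, THF, 0 °C to rt; aq. NH4Cl
Reagents that add atoms: methylmagnesium bromide C[Mg]Br
Why: Weinreb ketone synthesis: the chelated tetrahedral magnesium intermediate holds until work-up, so a single methyl adds and the C1 methyl ketone (C2 = CH3) results.

Step 9
Reactants: 11 (S)-5-(tert-butyldimethylsilyloxy)-3-methyl-3-(trimethylsilyloxy)pentan-2-one; 4 (Z)-2-[(tert-butyldiphenylsilyloxy)methyl]-3-iodoacrylic acid
Product: 14 (S)-2-[2-(tert-butyldimethylsilyloxy)ethyl]-5-[(Z)-3-(tert-butyldiphenylsilyloxy)-1-iodoprop-1-en-2-yl]-2-methylfuran-3(2H)-one, via acid chloride 12 (not isolated), via diketone 13 (not isolated)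
Conditions: 4, 1-chloro-N,N,2-trimethylprop-1-en-1-amine, CH2Cl2, 0 °C; then 11, MgBr2·OEt2, iPr2NEt, CH2Cl2, 0 °C to rt; work-up; then TsOH·H2O (cat.), CH2Cl2, rt
Reagents that add atoms: none
Why: The acid is converted to its chloride under neutral conditions, the methyl ketone (its only enolizable site) is C-acylated by soft enolization with MgBr2·OEt2 and iPr2NEt (Claisen-type acylation to the 1,3-diketone) with no nucleophile present that could add–eliminate at the iodoalkene, and acid then removes the TMS group and cyclodehydrates the hydroxy diketone to the 3(2H)-furanone (ring B) while the primary TBS and TBDPS ethers hold.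

Step 10
Reactants: 14 (S)-2-[2-(tert-butyldimethylsilyloxy)ethyl]-5-[(Z)-3-(tert-butyldiphenylsilyloxy)-1-iodoprop-1-en-2-yl]-2-methylfuran-3(2H)-one
Product: 15 (S)-5-[(Z)-3-(tert-butyldiphenylsilyloxy)-1-iodoprop-1-en-2-yl]-2-(2-hydroxyethyl)-2-methylfuran-3(2H)-one
Conditions: HF·pyridine, pyridine, THF, 0 °C
Reagents that add atoms: none
Why: Buffered fluoride desilylation distinguishes the primary TBS ether from the much more stable TBDPS ether.

Step 11
Reactants: 15 (S)-5-[(Z)-3-(tert-butyldiphenylsilyloxy)-1-iodoprop-1-en-2-yl]-2-(2-hydroxyethyl)-2-methylfuran-3(2H)-one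
Product: 16 2-[(S)-5-[(Z)-3-(tert-butyldiphenylsilyloxy)-1-iodoprop-1-en-2-yl]-2-methyl-3-oxo-2,3-dihydrofuran-2-yl]acetaldehyde
Conditions: Dess–Martin periodinane, pyridine, CH2Cl2, 0 °C to rt; used at once
Reagents that add atoms: none
Why: Dess–Martin oxidation under buffered, non-basic conditions should give the C8 aldehyde without β-elimination of the ring B oxygen.

Step 12
Reactants: 17 4-tert-butoxy-4-oxobutanoic acid (mono-tert-butyl succinate); 18 (S)-4-benzyl-2-oxazolidinone
Product: 20 tert-butyl 4-[(S)-4-benzyl-2-oxooxazolidin-3-yl]-4-oxobutanoate, via mixed anhydride 19 (not isolated)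
Conditions: pivaloyl chloride, Et3N, THF, −20 °C; then LiCl, 18, rt
Reagents that add atoms: none
Why: N-Acylation of the oxazolidinone through the mixed pivalic anhydride (imide formation); the hindered pivaloyl carbonyl is not attacked.

Step 13
Reactants: 20 tert-butyl 4-[(S)-4-benzyl-2-oxooxazolidin-3-yl]-4-oxobutanoate; 16 2-[(S)-5-[(Z)-3-(tert-butyldiphenylsilyloxy)-1-iodoprop-1-en-2-yl]-2-methyl-3-oxo-2,3-dihydrofuran-2-yl]acetaldehyde
Product: 22 tert-butyl (3R,4R)-3-[(S)-4-benzyl-2-oxooxazolidine-3-carbonyl]-4-hydroxy-5-[(S)-5-[(Z)-3-(tert-butyldiphenylsilyloxy)-1-iodoprop-1-en-2-yl]-2-methyl-3-oxo-2,3-dihydrofuran-2-yl]pentanoate, via boron enolate 21 (not isolated)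
Conditions: 20 (2 equiv), Bu2BOTf, iPr2NEt, CH2Cl2, 0 °C; then added at −78 °C to 16 precomplexed with Et2AlCl in CH2Cl2; aq. potassium sodium tartrate
Reagents that add atoms: none
Why: Anti-selective Lewis-acid-mediated variant of the Evans boron aldol reaction: the Z boron enolate, still chelated to the oxazolidinone carbonyl, adds through an open transition state to the Et2AlCl-complexed aldehyde on the face away from the benzyl group (sets C7, the same face as in alkylations of this auxiliary), and the bulky aluminium on the aldehyde oxygen enforces the anti relation (sets C8); the imide enolizes in preference to the tert-butyl ester and the remote C10 centre should have little influence.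

Step 14
Reactants: 22 tert-butyl (3R,4R)-3-[(S)-4-benzyl-2-oxooxazolidine-3-carbonyl]-4-hydroxy-5-[(S)-5-[(Z)-3-(tert-butyldiphenylsilyloxy)-1-iodoprop-1-en-2-yl]-2-methyl-3-oxo-2,3-dihydrofuran-2-yl]pentanoate
Product: 23 tert-butyl (3R,4R)-3-[(S)-4-benzyl-2-oxooxazolidine-3-carbonyl]-4-(tert-butyldimethylsilyloxy)-5-[(S)-5-[(Z)-3-(tert-butyldiphenylsilyloxy)-1-iodoprop-1-en-2-yl]-2-methyl-3-oxo-2,3-dihydrofuran-2-yl]pentanoate
Conditions: TBSOTf (1.2 equiv), 2,6-lutidine, CH2Cl2, −78 °C
Reagents that add atoms: tert-butyldimethylsilyl triflate CC(C)(C)[Si](C)(C)OS(=O)(=O)C(F)(F)F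
Why: Silylation of the hindered secondary C8 hydroxyl with the silyl triflate at −78 °C, where the tert-butyl ester is not cleaved; it blocks an 8,12-lactone and retro-aldol cleavage.

Step 15
Reactants: 23 tert-butyl (3R,4R)-3-[(S)-4-benzyl-2-oxooxazolidine-3-carbonyl]-4-(tert-butyldimethylsilyloxy)-5-[(S)-5-[(Z)-3-(tert-butyldiphenylsilyloxy)-1-iodoprop-1-en-2-yl]-2-methyl-3-oxo-2,3-dihydrofuran-2-yl]pentanoate
Product: 24 tert-butyl (3S,4R)-4-(tert-butyldimethylsilyloxy)-5-[(S)-5-[(Z)-3-(tert-butyldiphenylsilyloxy)-1-iodoprop-1-en-2-yl]-2-methyl-3-oxo-2,3-dihydrofuran-2-yl]-3-(hydroxymethyl)pentanoate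
Conditions: NaBH4, THF/H2O, 0 °C to rt
Reagents that add atoms: none
Why: Reductive cleavage of the N-acyloxazolidinone by borohydride gives the C6 primary alcohol; the imide is more electrophilic than the tert-butyl ester and the vinylogous ester carbonyl of ring B, and the bulky ester should not lactonize with the new hydroxyl.

Step 16
Reactants: 24 tert-butyl (3S,4R)-4-(tert-butyldimethylsilyloxy)-5-[(S)-5-[(Z)-3-(tert-butyldiphenylsilyloxy)-1-iodoprop-1-en-2-yl]-2-methyl-3-oxo-2,3-dihydrofuran-2-yl]-3-(hydroxymethyl)pentanoate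
Product: 25 tert-butyl (3R,4R)-4-(tert-butyldimethylsilyloxy)-5-[(S)-5-[(Z)-3-(tert-butyldiphenylsilyloxy)-1-iodoprop-1-en-2-yl]-2-methyl-3-oxo-2,3-dihydrofuran-2-yl]-3-formylpentanoate
Conditions: Dess–Martin periodinane, pyridine, CH2Cl2, 0 °C to rt; used at once
Reagents that add atoms: none
Why: Dess–Martin oxidation should give the α-branched β-silyloxy C6 aldehyde without epimerization at C7 or β-elimination.

Step 17
Reactants: 25 tert-butyl (3R,4R)-4-(tert-butyldimethylsilyloxy)-5-[(S)-5-[(Z)-3-(tert-butyldiphenylsilyloxy)-1-iodoprop-1-en-2-yl]-2-methyl-3-oxo-2,3-dihydrofuran-2-yl]-3-formylpentanoate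
Product: 26 tert-butyl 2-[(4Z,6R,7S,8R,10S)-8-(tert-butyldimethylsilyloxy)-15-(tert-butyldiphenylsilyloxy)-6-hydroxy-1-oxo-3,10-epoxy-11,12,13-trinorgermacra-2,4-dien-7-yl]acetate
Conditions: CrCl2 (15 equiv), NiCl2 (1 mol% of the CrCl2), degassed DMSO/THF, rt, slow addition of 25 to 2 mM
Reagents that add atoms: none
Why: CrCl2 reduces NiCl2 to zerovalent nickel, which inserts into the C5–I bond; transmetalation gives a Z alkenyl species of trivalent chromium with retention of olefin geometry, and this adds to the C6 aldehyde to give a chromium alkoxide that is protonated on work-up. The closest known reaction type is the Nozaki–Hiyama–Kishi alkenyl iodide–aldehyde macrocyclization used for medium and large carbocycles. Ring A closes by C5–C6 bond formation in an exo-trig attack of C5 on the aldehyde carbon, which forms the ten-membered carbocycle (nine atoms in the shortest circuit through the ring B oxygen). The new C6 stereocentre is set by C7: in the Felkin–Anh arrangement the ring-forming C8 branch lies anti to the incoming C5, C11 sits next to the carbonyl oxygen and C5 passes over C7–H, which should give the 6R carbinol with its oxygen trans to C11. The step needs chemoselectivity for the aldehyde over the ring B ketone and the ester, retention of the Z geometry, and cyclization over oligomerization; alkenylchromium reagents add to aldehydes far faster than to vinylogous esters or esters, the Z iodoalkene held on the flat furanone already turns C5 toward C6, and slow addition at high dilution suppresses intermolecular coupling.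

Step 18
Reactants: 26 tert-butyl 2-[(4Z,6R,7S,8R,10S)-8-(tert-butyldimethylsilyloxy)-15-(tert-butyldiphenylsilyloxy)-6-hydroxy-1-oxo-3,10-epoxy-11,12,13-trinorgermacra-2,4-dien-7-yl]acetate
Product: 27 (4Z,6R,7S,8R,10S)-8-(tert-butyldimethylsilyloxy)-15-(tert-butyldiphenylsilyloxy)-1-oxo-3,10-epoxy-13-norgermacra-2,4-dien-12,6-olide
Conditions: TsOH·H2O (cat.), toluene, 40 °C
Reagents that add atoms: none
Why: Acid-catalysed intramolecular transesterification (lactonization) of the γ-hydroxy tert-butyl ester closes ring C trans-fused with loss of tert-butanol; only O6 is free, so no 8,12-lactone can form, and catalytic acid in toluene should spare both silyl ethers.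

Step 19
Reactants: 27 (4Z,6R,7S,8R,10S)-8-(tert-butyldimethylsilyloxy)-15-(tert-butyldiphenylsilyloxy)-1-oxo-3,10-epoxy-13-norgermacra-2,4-dien-12,6-olide
Product: 30 (4Z,6R,7S,8R,10S)-8-(tert-butyldimethylsilyloxy)-15-(tert-butyldiphenylsilyloxy)-1-oxo-3,10-epoxygermacra-2,4,11(13)-trien-12,6-olide, via Mannich base 28 (not isolated), via ammonium iodide 29 (not isolated)
Conditions: LiN(iPr)2, THF, −78 °C; Me2N=CH2 I, −78 °C to rt; then MeI, MeOH/CH2Cl2, rt; then aq. NaHCO3
Reagents that add atoms: dimethylmethyleneiminium iodide C=[N+](C)C.[I-]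
Why: α-Methylenation by the Mannich route: the lactone enolate (C11 is the only acidic position) is aminomethylated, the amine is quaternized with MeI and eliminated with mild base (Hofmann-type elimination) to the exocyclic C11=C13 olefin; O8 is still silylated, so no ester competes with the lactone for the base.

Step 20
Reactants: 30 (4Z,6R,7S,8R,10S)-8-(tert-butyldimethylsilyloxy)-15-(tert-butyldiphenylsilyloxy)-1-oxo-3,10-epoxygermacra-2,4,11(13)-trien-12,6-olide
Product: 31 (4Z,6R,7R,8R,10S)-15-(tert-butyldiphenylsilyloxy)-8-hydroxy-1-oxo-3,10-epoxygermacra-2,4,11(13)-trien-12,6-olide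
Conditions: HF·pyridine, pyridine, THF, 0 °C to rt
Reagents that add atoms: none
Why: Desilylation: buffered HF·pyridine should cleave the secondary TBS ether well before the primary TBDPS ether and is non-basic toward the methylene lactone.

Step 21
Reactants: 31 (4Z,6R,7R,8R,10S)-15-(tert-butyldiphenylsilyloxy)-8-hydroxy-1-oxo-3,10-epoxygermacra-2,4,11(13)-trien-12,6-olide
Product: 32 (4Z,6R,7R,8R,10S)-15-(tert-butyldiphenylsilyloxy)-8-(2-methylpropanoyloxy)-1-oxo-3,10-epoxygermacra-2,4,11(13)-trien-12,6-olide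
Conditions: (iPrCO)2O, DMAP (cat.), Et3N, CH2Cl2, 0 °C to rt
Reagents that add atoms: isobutyric anhydride CC(C)C(=O)OC(=O)C(C)C
Why: DMAP-catalysed acylation (esterification) of the hindered secondary C8 alcohol, the only free hydroxyl; the configuration at C8 is retained.

Step 22
Reactants: 32 (4Z,6R,7R,8R,10S)-15-(tert-butyldiphenylsilyloxy)-8-(2-methylpropanoyloxy)-1-oxo-3,10-epoxygermacra-2,4,11(13)-trien-12,6-olide
Product: 33 (4Z,6R,7R,8R,10S)-15-hydroxy-8-(2-methylpropanoyloxy)-1-oxo-3,10-epoxygermacra-2,4,11(13)-trien-12,6-olide (CNP0176924.2)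
Conditions: aq. HF (48%), MeCN, 0 °C to rt
Reagents that add atoms: none
Why: Acidic fluoride desilylation should remove the TBDPS ether without touching the isobutyrate or adding to the methylene lactone, and frees the C15 alcohol of the target.

**Compound list**

1 | methyl propiolate | COC(=O)C#C | starting material
2 | methyl (Z)-2-(hydroxymethyl)-3-iodoacrylate | COC(=O)/C(CO)=C\I | intermediate
3 | methyl (Z)-2-[(tert-butyldiphenylsilyloxy)methyl]-3-iodoacrylate | COC(=O)/C(CO[Si](c1ccccc1)(c1ccccc1)C(C)(C)C)=C\I | intermediate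
4 | (Z)-2-[(tert-butyldiphenylsilyloxy)methyl]-3-iodoacrylic acid | OC(=O)/C(CO[Si](c1ccccc1)(c1ccccc1)C(C)(C)C)=C\I | intermediate
5 | (S)-citramalic acid | OC(=O)[C@](C)(CC(O)=O)O | starting material
6 | 2-[(S)-2,2,4-trimethyl-5-oxo-1,3-dioxolan-4-yl]acetic acid | CC1(C)OC(=O)[C@](C)(CC(=O)O)O1 | intermediate
7 | (S)-5-(2-hydroxyethyl)-2,2,5-trimethyl-1,3-dioxolan-4-one | CC1(C)OC(=O)[C@](C)(CCO)O1 | intermediate
8 | (S)-2,4-dihydroxy-N-methoxy-N,2-dimethylbutanamide | CON(C)C(=O)[C@](C)(CCO)O | intermediate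
9 | (S)-4-(tert-butyldimethylsilyloxy)-2-hydroxy-N-methoxy-N,2-dimethylbutanamide (mono-TBS ether) | CON(C)C(=O)[C@](C)(CCO[Si](C)(C)C(C)(C)C)O | intermediate (not isolated)
10 | (S)-4-(tert-butyldimethylsilyloxy)-N-methoxy-N,2-dimethyl-2-(trimethylsilyloxy)butanamide | CON(C)C(=O)[C@](C)(CCO[Si](C)(C)C(C)(C)C)O[Si](C)(C)C | intermediate
11 | (S)-5-(tert-butyldimethylsilyloxy)-3-methyl-3-(trimethylsilyloxy)pentan-2-one | CC(=O)[C@](C)(CCO[Si](C)(C)C(C)(C)C)O[Si](C)(C)C | intermediate
12 | (Z)-2-[(tert-butyldiphenylsilyloxy)methyl]-3-iodoacryloyl chloride | ClC(=O)/C(CO[Si](c1ccccc1)(c1ccccc1)C(C)(C)C)=C\I | intermediate (not isolated)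
13 | (1Z,6S)-8-(tert-butyldimethylsilyloxy)-2-[(tert-butyldiphenylsilyloxy)methyl]-1-iodo-6-methyl-6-(trimethylsilyloxy)oct-1-ene-3,5-dione | I/C=C(/CO[Si](c1ccccc1)(c1ccccc1)C(C)(C)C)C(=O)CC(=O)[C@](C)(CCO[Si](C)(C)C(C)(C)C)O[Si](C)(C)C | intermediate (not isolated)
14 | (S)-2-[2-(tert-butyldimethylsilyloxy)ethyl]-5-[(Z)-3-(tert-butyldiphenylsilyloxy)-1-iodoprop-1-en-2-yl]-2-methylfuran-3(2H)-one | CC(C)(C)[Si](C)(C)OCC[C@]1(C)OC(=CC1=O)/C(CO[Si](c1ccccc1)(c1ccccc1)C(C)(C)C)=C\I | intermediate
15 | (S)-5-[(Z)-3-(tert-butyldiphenylsilyloxy)-1-iodoprop-1-en-2-yl]-2-(2-hydroxyethyl)-2-methylfuran-3(2H)-one | OCC[C@]1(C)OC(=CC1=O)/C(CO[Si](c1ccccc1)(c1ccccc1)C(C)(C)C)=C\I | intermediate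
16 | 2-[(S)-5-[(Z)-3-(tert-butyldiphenylsilyloxy)-1-iodoprop-1-en-2-yl]-2-methyl-3-oxo-2,3-dihydrofuran-2-yl]acetaldehyde | O=CC[C@]1(C)OC(=CC1=O)/C(CO[Si](c1ccccc1)(c1ccccc1)C(C)(C)C)=C\I | intermediate
17 | 4-tert-butoxy-4-oxobutanoic acid (mono-tert-butyl succinate) | CC(C)(C)OC(=O)CCC(=O)O | starting material
18 | (S)-4-benzyl-2-oxazolidinone | O=C1N[C@@H](Cc2ccccc2)CO1 | starting material
19 | 4-tert-butoxy-4-oxobutanoic pivalic anhydride | CC(C)(C)OC(=O)CCC(=O)OC(=O)C(C)(C)C | intermediate (not isolated)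
20 | tert-butyl 4-[(S)-4-benzyl-2-oxooxazolidin-3-yl]-4-oxobutanoate | CC(C)(C)OC(=O)CCC(=O)N1[C@@H](Cc2ccccc2)COC1=O | intermediate
21 | (Z)-dibutylboron enolate of 20 | CCCCB(CCCC)O/C(=C\CC(=O)OC(C)(C)C)N1[C@@H](Cc2ccccc2)COC1=O | intermediate (not isolated)
22 | tert-butyl (3R,4R)-3-[(S)-4-benzyl-2-oxooxazolidine-3-carbonyl]-4-hydroxy-5-[(S)-5-[(Z)-3-(tert-butyldiphenylsilyloxy)-1-iodoprop-1-en-2-yl]-2-methyl-3-oxo-2,3-dihydrofuran-2-yl]pentanoate | CC(C)(C)OC(=O)C[C@@H](C(=O)N1[C@@H](Cc2ccccc2)COC1=O)[C@H](O)C[C@]1(C)OC(=CC1=O)/C(CO[Si](c1ccccc1)(c1ccccc1)C(C)(C)C)=C\I | intermediate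
23 | C8 TBS ether of 22 | CC(C)(C)OC(=O)C[C@@H](C(=O)N1[C@@H](Cc2ccccc2)COC1=O)[C@H](O[Si](C)(C)C(C)(C)C)C[C@]1(C)OC(=CC1=O)/C(CO[Si](c1ccccc1)(c1ccccc1)C(C)(C)C)=C\I | intermediate
24 | tert-butyl (3S,4R)-4-(tert-butyldimethylsilyloxy)-5-[(S)-5-[(Z)-3-(tert-butyldiphenylsilyloxy)-1-iodoprop-1-en-2-yl]-2-methyl-3-oxo-2,3-dihydrofuran-2-yl]-3-(hydroxymethyl)pentanoate | CC(C)(C)OC(=O)C[C@@H](CO)[C@H](O[Si](C)(C)C(C)(C)C)C[C@]1(C)OC(=CC1=O)/C(CO[Si](c1ccccc1)(c1ccccc1)C(C)(C)C)=C\I | intermediate
25 | tert-butyl (3R,4R)-4-(tert-butyldimethylsilyloxy)-5-[(S)-5-[(Z)-3-(tert-butyldiphenylsilyloxy)-1-iodoprop-1-en-2-yl]-2-methyl-3-oxo-2,3-dihydrofuran-2-yl]-3-formylpentanoate (open-chain iodoalkenyl furanone with C6 aldehyde) | CC(C)(C)OC(=O)C[C@@H](C=O)[C@H](O[Si](C)(C)C(C)(C)C)C[C@]1(C)OC(=CC1=O)/C(CO[Si](c1ccccc1)(c1ccccc1)C(C)(C)C)=C\I | intermediate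
26 | tert-butyl 2-[(4Z,6R,7S,8R,10S)-8-(tert-butyldimethylsilyloxy)-15-(tert-butyldiphenylsilyloxy)-6-hydroxy-1-oxo-3,10-epoxy-11,12,13-trinorgermacra-2,4-dien-7-yl]acetate (macrocyclic C6 allylic alcohol) | CC(C)(C)OC(=O)C[C@H]1[C@H](O)/C=C(/CO[Si](c2ccccc2)(c2ccccc2)C(C)(C)C)C2=CC(=O)[C@@](C)(O2)C[C@H]1O[Si](C)(C)C(C)(C)C | intermediate
27 | (4Z,6R,7S,8R,10S)-8-(tert-butyldimethylsilyloxy)-15-(tert-butyldiphenylsilyloxy)-1-oxo-3,10-epoxy-13-norgermacra-2,4-dien-12,6-olide | C1C(=O)O[C@@H]2/C=C(/CO[Si](c4ccccc4)(c4ccccc4)C(C)(C)C)C3=CC(=O)[C@](C)(C[C@@H](O[Si](C)(C)C(C)(C)C)[C@@H]12)O3 | intermediate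
28 | 11-(dimethylaminomethyl) derivative of 27 (Mannich base, C11 epimers) | CN(C)CC1C(=O)O[C@@H]2/C=C(/CO[Si](c4ccccc4)(c4ccccc4)C(C)(C)C)C3=CC(=O)[C@](C)(C[C@@H](O[Si](C)(C)C(C)(C)C)[C@@H]12)O3 | intermediate (not isolated)
29 | 11-(trimethylammoniomethyl) derivative of 27, iodide | C[N+](C)(C)CC1C(=O)O[C@@H]2/C=C(/CO[Si](c4ccccc4)(c4ccccc4)C(C)(C)C)C3=CC(=O)[C@](C)(C[C@@H](O[Si](C)(C)C(C)(C)C)[C@@H]12)O3.[I-] | intermediate (not isolated)
30 | (4Z,6R,7S,8R,10S)-8-(tert-butyldimethylsilyloxy)-15-(tert-butyldiphenylsilyloxy)-1-oxo-3,10-epoxygermacra-2,4,11(13)-trien-12,6-olide | C=C1C(=O)O[C@@H]2/C=C(/CO[Si](c4ccccc4)(c4ccccc4)C(C)(C)C)C3=CC(=O)[C@](C)(C[C@@H](O[Si](C)(C)C(C)(C)C)[C@@H]12)O3 | intermediate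
31 | (4Z,6R,7R,8R,10S)-15-(tert-butyldiphenylsilyloxy)-8-hydroxy-1-oxo-3,10-epoxygermacra-2,4,11(13)-trien-12,6-olide | C=C1C(=O)O[C@@H]2/C=C(/CO[Si](c4ccccc4)(c4ccccc4)C(C)(C)C)C3=CC(=O)[C@](C)(C[C@@H](O)[C@@H]12)O3 | intermediate
32 | (4Z,6R,7R,8R,10S)-15-(tert-butyldiphenylsilyloxy)-8-(2-methylpropanoyloxy)-1-oxo-3,10-epoxygermacra-2,4,11(13)-trien-12,6-olide | C=C1C(=O)O[C@@H]2/C=C(/CO[Si](c4ccccc4)(c4ccccc4)C(C)(C)C)C3=CC(=O)[C@](C)(C[C@@H](OC(=O)C(C)C)[C@@H]12)O3 | intermediate
33 | (4Z,6R,7R,8R,10S)-15-hydroxy-8-(2-methylpropanoyloxy)-1-oxo-3,10-epoxygermacra-2,4,11(13)-trien-12,6-olide (CNP0176924.2) | C=C1C(=O)O[C@@H]2/C=C(/CO)C3=CC(=O)[C@](C)(C[C@@H](OC(=O)C(C)C)[C@@H]12)O3 | target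

**Step count**

Total steps: 22. Longest linear sequence: 18 steps (steps 4 to 11 and 13 to 22, from (S)-citramalic acid).

**Steps most likely to fail, with fallbacks**

Step 17 (ring closure). The addition may show poor facial selectivity at C6, since a ring-forming transition state need not follow the open-chain Felkin–Anh preference, and intermolecular coupling or protodeiodination may compete. The fallback sets out from 25 and salvages the wrong epimer. The C6 epimer of 26 F1, formed in the same cyclization, would be treated with trimethylsilyl triflate and 2,6-lutidine in CH2Cl2 at 0 °C, which converts the tert-butyl ester to the silyl ester and caps O6, giving the bis(trimethylsilyl) derivative F2. Mild aqueous acid on work-up would free the 6-epi seco acid F3. Mitsunobu lactonization of F3 (PPh3, diisopropyl azodicarboxylate, THF, 0 °C), run at once, would close ring C with inversion at C6 and return to the route at lactone 27.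

Step 13 (anti-aldol). The anti selectivity of the open transition state may erode with this β-branched, Lewis-basic aldehyde, and the aluminium-complexed aldehyde may lose the ring B oxygen by β-elimination. The fallback sets out from 16 and changes the donor to the aldehyde oxidation level. Slow addition of commercial tert-butyl 4-oxobutanoate to 16 with (R)-proline in DMF at 4 °C (enamine cross-aldol of two aldehydes, anti-selective, with the sense of induction mirror-imaged from the natural proline series) would give tert-butyl (3R,4R)-3-formyl-4-hydroxy-5-[(S)-5-[(Z)-3-(tert-butyldiphenylsilyloxy)-1-iodoprop-1-en-2-yl]-2-methyl-3-oxo-2,3-dihydrofuran-2-yl]pentanoate F4. Silylation of F4 with TBSOTf and 2,6-lutidine at −78 °C returns to the route at aldehyde 25, with no auxiliary, reduction or oxidation needed.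

Step 9 (ring B). The acid chloride may react at oxygen or at the β-iodo carbon instead of giving C-acylation, the iodoalkene may isomerize from Z to E, and early loss of the primary silyl ether would open a competing cyclization. The fallback sets out from 3 and 11 and builds the diketone by aldol addition and oxidation. Reduction of 3 with iBu2AlH in CH2Cl2 at −78 °C would give (E)-2-[(tert-butyldiphenylsilyloxy)methyl]-3-iodoprop-2-en-1-ol F5, and MnO2 in CH2Cl2 would give (Z)-2-[(tert-butyldiphenylsilyloxy)methyl]-3-iodoprop-2-enal F6. The lithium enolate of 11 (LiN(iPr)2, THF, −78 °C) would add 1,2 to F6 to give the β-hydroxy ketone F7. Dess–Martin oxidation of F7 gives diketone 13, and TsOH·H2O in CH2Cl2 then returns to the route at furanone 14.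

Further compounds
F1 | step 17 | C6 epimer of 26 (6S alcohol, tert-butyl ester) | CC(C)(C)OC(=O)C[C@H]1[C@@H](O)/C=C(/CO[Si](c2ccccc2)(c2ccccc2)C(C)(C)C)C2=CC(=O)[C@@](C)(O2)C[C@H]1O[Si](C)(C)C(C)(C)C
F2 | step 17 | bis(trimethylsilyl) derivative of the 6-epi seco acid (C12 trimethylsilyl ester, O6 trimethylsilyl ether) | C[Si](C)(C)OC(=O)C[C@H]1[C@@H](O[Si](C)(C)C)/C=C(/CO[Si](c2ccccc2)(c2ccccc2)C(C)(C)C)C2=CC(=O)[C@@](C)(O2)C[C@H]1O[Si](C)(C)C(C)(C)C
F3 | step 17 | 6-epi seco acid (C12 carboxylic acid, free 6S hydroxyl) | OC(=O)C[C@H]1[C@@H](O)/C=C(/CO[Si](c2ccccc2)(c2ccccc2)C(C)(C)C)C2=CC(=O)[C@@](C)(O2)C[C@H]1O[Si](C)(C)C(C)(C)C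
F4 | step 13 | tert-butyl (3R,4R)-3-formyl-4-hydroxy-5-[(S)-5-[(Z)-3-(tert-butyldiphenylsilyloxy)-1-iodoprop-1-en-2-yl]-2-methyl-3-oxo-2,3-dihydrofuran-2-yl]pentanoate | CC(C)(C)OC(=O)C[C@@H](C=O)[C@H](O)C[C@]1(C)OC(=CC1=O)/C(CO[Si](c1ccccc1)(c1ccccc1)C(C)(C)C)=C\I
F5 | step 9 | (E)-2-[(tert-butyldiphenylsilyloxy)methyl]-3-iodoprop-2-en-1-ol | OC/C(CO[Si](c1ccccc1)(c1ccccc1)C(C)(C)C)=C\I
F6 | step 9 | (Z)-2-[(tert-butyldiphenylsilyloxy)methyl]-3-iodoprop-2-enal | O=C/C(CO[Si](c1ccccc1)(c1ccccc1)C(C)(C)C)=C\I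
F7 | step 9 | (1Z,6S)-8-(tert-butyldimethylsilyloxy)-2-[(tert-butyldiphenylsilyloxy)methyl]-3-hydroxy-1-iodo-6-methyl-6-(trimethylsilyloxy)oct-1-en-5-one (C3 epimers) | I/C=C(/CO[Si](c1ccccc1)(c1ccccc1)C(C)(C)C)C(O)CC(=O)[C@](C)(CCO[Si](C)(C)C(C)(C)C)O[Si](C)(C)C
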